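The ten-membered ring A is read as a 1,5-diene: the C1 ketone as its enol ether C1=C10 and the 4,5-epoxide as the alkene C4=C5, linked through C2–C3. This array is the ring-opened form of a bicyclo[2.2.0]hexane, so ring A can be stored in a six-four-four tricycle. One irradiation joins a quinic-acid-derived (4R,5R)-3-methyl-4,5-bis(silyloxy)cyclohexenone (C5–C10) to 1-methyl-2-silyloxycyclobutene (C1–C4), forming C1–C10, C4–C5 and the central cyclobutane. The rigid adduct is used to set C6 and to build the butenolide; heat then cleaves C1–C4 and C5–C10 and releases ring A.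

Key step: step 12

Remarks on the chemistry
- Numbering: germacrane numbering is used for all intermediates. Cyclohexenone ring atoms C1–C6 become C6, C5, C10, C9, C8, C7. The cyclobutene carbons become C1 (oxygen-bearing), C4 (methyl-bearing), C2 and C3.
- (−)-Quinic acid is written with all four ring stereocentres. A SMILES that marks only C3 and C5 does not define the compound.
- O1 carries TBS instead of TMS, because it must survive nine steps as a tertiary ether and then leave the thermolysis as an isolable enol ether.
- C11–C13 come from 2-(acetoxymethyl)acrylic acid. A pyruvate unit would leave C13 as a bare methyl group that cannot be oxidised selectively later.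
- C6 and the butenolide are made on the tricycle, where C6 is the only ketone, C1 is a plain silyl ether, no enolate sits next to O8, and C9-OH is neopentylic, so O8 and O9 can be told apart. The price is the loss of the enone during ring opening, which is treated under step 20.
- Assumption: 29 is drawn with C2 and C9 cis at C1=C10. The other geometry would give the same 30.

Step 1
Reactants: 1 (−)-quinic acid
Product: 2 methyl quinate 4,5-(butane-2,3-diacetal)
Conditions: butane-2,3-dione, HC(OMe)3, MeOH, CSA (cat.), reflux
Reagents that add atoms: butane-2,3-dione, CC(=O)C(C)=O; methanol, CO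
Why: Acid-catalysed butane-2,3-diacetal formation selects the only trans-diequatorial diol (O4/O5 of quinic acid, the later O9/O8) with both methoxy groups axial under anomeric control, and Fischer esterification runs in the same pot.

Step 2
Reactants: 2 methyl quinate 4,5-(butane-2,3-diacetal)
Product: 3 triol (CO2Me of 2 reduced to CH2OH)
Conditions: NaBH4, EtOH, 0 °C to rt
Reagents that add atoms: none
Why: Borohydride reduction of an α-hydroxy ester, activated by the neighbouring hydroxyl, gives the 1,2-diol needed for cleavage without touching the acetal.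

Step 3
Reactants: 3 triol
Product: 4 3-hydroxy-4,5-(butane-2,3-diacetal)cyclohexanone (3-OH cis to O4)
Conditions: NaIO4, H2O/CH2Cl2, pH 7 buffer, 0 °C
Reagents that add atoms: none
Why: Periodate glycol cleavage (Malaprade reaction) removes the exocyclic carbon and turns the former C1 of quinic acid into the ketone that becomes C6.

Step 4
Reactants: 4 hydroxy ketone
Product: 6 (4R,5R)-4,5-dihydroxycyclohex-2-enone butane-2,3-diacetal, via mesylate 5 (not isolated)
Conditions: MsCl, Et3N, CH2Cl2, 0 °C
Reagents that add atoms: methanesulfonyl chloride, CS(=O)(=O)Cl (stays in 5 only)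
Why: Mesylation of the only free hydroxyl followed by E1cB elimination gives the enone, while the locked equatorial acetal oxygens are poor leaving groups and stay in place.

Step 5
Reactants: 6 diacetal enone
Product: 7 TMS enol ether of the 3-methyl ketone (methyl axial, cis to O9)
Conditions: MeLi, CuI, Et2O, 0 °C; then 6, TMSCl, −78 °C
Reagents that add atoms: lithium dimethylcuprate (made in the flask from MeLi and CuI), [Li+].C[Cu-]C; chlorotrimethylsilane, C[Si](C)(C)Cl
Why: Gilman cuprate 1,4-addition accelerated by TMSCl brings the C14 methyl axially to C10 and traps the regiodefined enolate as its silyl ether, and the new centre is erased again in step 6.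

Step 6
Reactants: 7 TMS enol ether
Product: 8 (4R,5R)-4,5-dihydroxy-3-methylcyclohex-2-enone butane-2,3-diacetal
Conditions: Pd(OAc)2 (1.05 equiv), MeCN, rt
Reagents that add atoms: none
Why: Saegusa–Ito oxidation (palladation of the enol ether, then β-hydride elimination) restores the C5=C10 double bond with the methyl group in place.

Step 7
Reactants: 8 diacetal methyl enone
Product: 9 (4R,5R)-4,5-dihydroxy-3-methylcyclohex-2-enone
Conditions: TFA/H2O (9:1), CH2Cl2, 0 °C to rt
Reagents that add atoms: none
Why: Aqueous-acid acetal hydrolysis frees the trans-diol, whose two stereocentres take no part in the reaction.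

Step 8
Reactants: 9 diol enone
Product: 10 (4R,5R)-4,5-bis(tert-butyldimethylsilyloxy)-3-methylcyclohex-2-enone
Conditions: TBSOTf, 2,6-lutidine, CH2Cl2, −78 to 0 °C
Reagents that add atoms: tert-butyldimethylsilyl triflate, CC(C)(C)[Si](C)(C)OS(=O)(=O)C(F)(F)F
Why: Silyl triflate/lutidine silylation needs no strong base, so the β-hydroxy enone does not eliminate, and the two bulky vicinal silyl ethers together with A(1,2) strain from the C10 methyl favour the diaxial half-chair that controls the face in step 12.

Step 9
Reactants: 11 cyclobutanone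
Product: 12 N-isopropylcyclobutanimine
Conditions: iPrNH2, 4 Å MS, Et2O, rt
Reagents that add atoms: isopropylamine, CC(C)N
Why: Imine condensation converts cyclobutanone, whose own enolate self-condenses, into a precursor of a well-behaved azaenolate.

Step 10
Reactants: 12 N-isopropylcyclobutanimine; 13 iodomethane
Product: 16 2-methylcyclobutanone (racemic), via lithio enamide 14 (not isolated), via methylated imine 15 (not isolated)
Conditions: LDA, THF, 0 °C; MeI, −78 °C to rt; aq. oxalic acid, Et2O, rt
Reagents that add atoms: iodomethane (13), CI; water, O; LDA, [Li+].CC(C)[N-]C(C)C (lithium in 14 only)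
Why: Metalloenamine alkylation gives clean monomethylation and mild acid hydrolysis returns the ketone, whose racemic centre becomes sp2 in step 11.

Step 11
Reactants: 16 2-methylcyclobutanone
Product: 17 1-methyl-2-(tert-butyldimethylsilyloxy)cyclobutene
Conditions: TBSOTf, Et3N, CH2Cl2, 0 °C to rt; distillation
Reagents that add atoms: tert-butyldimethylsilyl triflate, CC(C)(C)[Si](C)(C)OS(=O)(=O)C(F)(F)F
Why: Soft enolisation under equilibrating conditions (silyl triflate, amine, ammonium triflate as proton shuttle) favours the tetrasubstituted enol ether, and the less substituted isomer, which would be the more reactive alkene in step 12, is removed by distillation.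

Step 12
Reactants: 10 bis-TBS methyl enone; 17 silyloxycyclobutene
Product: 18 cis-anti-cis six-four-four photoadduct (tricyclo[4.4.0.0(2,5)]decan-7-one skeleton; cyclobutane on the face anti to O9; C2–C3 anti to the six-membered ring; O1 and C15 turned towards it)
Conditions: hν (medium-pressure Hg lamp, uranium-glass filter, λ > 330 nm), 17 (5 equiv), hexane, −40 °C; then filtration through basic Al2O3
Reagents that add atoms: none
Why: Light absorbed by the enone of 10 gives, after intersystem crossing, its twisted π,π* triplet, which attacks the electron-rich C1=C4 bond of 17 to form a triplet 1,4-biradical that closes after spin inversion; this is the stepwise enone–alkene [2+2] photocycloaddition, a reaction type established for cyclobutenes as the alkene partner. The one ring closed is the central cyclobutane C1–C4–C5–C10, assembled intermolecularly from the two new bonds C1–C10 and C4–C5 (radical addition to the alkene, then 1,4-biradical recombination) and sharing one edge with each ring already present. Head-to-tail orientation is required and rests on the silyloxy donor, which pairs the oxygen-bearing C1 with the β-carbon C10 and the nucleophilic C4 with the α-carbon C5 and lets the reaction run through an α-silyloxy- or α-keto-stabilised radical. C10 and C5 are set by the enone face: A(1,2) strain with the C10 methyl and the bulk of the two TBS groups hold O9 pseudoaxial, so the alkene enters anti to O9, and the junction ends cis because C5 is enolisable and the alumina filtration relaxes any strained trans fusion. C1 and C4 are set together, since the cyclobutene can only add suprafacially, by the anti approach that keeps C2–C3 away from the six-membered ring, which gives the cis-anti-cis adduct. An excess of 17 and light above 330 nm hold down enone dimerisation and secondary photolysis of the product ketone.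

Step 13
Reactants: 18 photoadduct
Product: 19 7-methylene ketone
Conditions: (CH2O)n, iPr2NH·TFA, THF, reflux
Reagents that add atoms: paraformaldehyde (as formaldehyde), C=O
Why: Mannich-type α-methylenation (iminium formation, attack of the enol, loss of the amine) can only be completed at the C7 methylene, because C5 carries a single hindered hydrogen, and the weakly acidic medium avoids a metal enolate next to the C8 silyl ether.

Step 14
Reactants: 19 7-methylene ketone
Product: 20 allylic alcohol (O6 cis to C4 and to O8, H6 on the convex face)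
Conditions: NaBH4, CeCl3·7H2O, MeOH/THF, −78 to −40 °C
Reagents that add atoms: none
Why: In this Luche 1,2-reduction hydride reaches C6 from the convex face opposite the cyclobutane, the concave face being blocked by C15 and the C1 silyl ether, which places O6 cis to C4 and O8 and so sets C6 as in the target.

Step 15
Reactants: 21 2-(bromomethyl)acrylic acid
Product: 22 2-(acetoxymethyl)acrylic acid
Conditions: KOAc, AcOH, BHT, 80 °C
Reagents that add atoms: potassium acetate, CC(=O)[O-].[K+]
Why: SN2 displacement of the allylic bromide by acetate (the SN2' mode gives the same product) supplies C11, C12 and C13 with the C13 oxygen and its acetyl group already in place.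

Step 16
Reactants: 20 allylic alcohol; 22 2-(acetoxymethyl)acrylic acid
Product: 24 O6 2-(acetoxymethyl)acrylate of 20, via mixed anhydride 23 (not isolated)
Conditions: 22, 2,4,6-trichlorobenzoyl chloride, Et3N, toluene, rt; then 20, DMAP (cat.), 40 °C
Reagents that add atoms: 2,4,6-trichlorobenzoyl chloride, O=C(Cl)c1c(Cl)cc(Cl)cc1Cl (its acyl group stays in 23 only)
Why: Yamaguchi esterification through the mixed anhydride acylates the hindered secondary alcohol with retention at C6.

Step 17
Reactants: 24 diene ester
Product: 25 tetracyclic 7(11)-en-12,6-olide (13-OAc; O8, O9 and O1 as TBS ethers)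
Conditions: second-generation Hoveyda–Grubbs catalyst (10 mol%), toluene (0.005 M), 80 °C, Ar sparge
Reagents that add atoms: none
Why: Ring-closing metathesis of the two 1,1-disubstituted alkenes closes the five-membered lactone and creates the tetrasubstituted C7=C11 bond without regio- or stereochemical ambiguity, driven by loss of ethylene.

Step 18
Reactants: 25 tris-TBS butenolide
Product: 26 8,9-diol (O1 still TBS)
Conditions: HF·pyridine, pyridine, THF, 0 °C to rt
Reagents that add atoms: none
Why: Fluoride-mediated desilylation removes the two secondary silyl ethers, whereas the tertiary C1 silyl ether, flanked by quaternary C4 and C10, reacts far more slowly.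

Step 19
Reactants: 26 8,9-diol; 27 methacrylic anhydride
Product: 28 8-O-methacrylate (9-OH free)
Conditions: 27 (1.1 equiv), Et3N, DMAP (cat.), CH2Cl2, −20 °C
Reagents that add atoms: methacrylic anhydride (27), C=C(C)C(=O)OC(=O)C(C)=C
Why: DMAP-catalysed acylation is steered by sterics to the C8 hydroxyl, because the C9 hydroxyl is neopentylic next to quaternary C10.

Step 20
Reactants: 28 tetracyclic methacrylate
Product: 29 (4E)-1-(tert-butyldimethylsilyloxy)germacra-1(10),4,7(11)-trien-12,6-olide with 8-O-methacrylate, 9-OH and 13-OAc (C6, C8, C9 as in the target; C2 and C9 cis at C1=C10)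
Conditions: toluene (0.005 M, degassed), BHT, silylated sealed tube, 130 °C
Reagents that add atoms: none
Why: In this thermal cycloreversion of a bicyclo[2.2.0]hexane, homolysis of the strained, donor-substituted C1–C4 bond gives a cyclohexane-1,4-diyl that cleaves the fully substituted C5–C10 bond, and both the boat form and the favoured chair form of the diyl (C6 equatorial) lead to E geometry at C4=C5, while the geometry at C1=C10 has no consequence.

Step 21
Reactants: 29 silyl enol ether
Product: 30 (4E,10S)-1-oxogermacra-4,7(11)-dien-12,6-olide with 8-O-methacrylate, 9-OH and 13-OAc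
Conditions: HF·pyridine, pyridine, THF, −20 °C
Reagents that add atoms: none
Why: Fluoride-induced cleavage of the silyl enol ether ends in a kinetic protonation in which A(1,3) strain holds H9 in the plane of C1=C10, C8 and the rest of ring A cover one face, and the proton enters C10 from the open face on the side of the free C9 hydroxyl, which sets 10S under acidic conditions that avoid epimerisation and retro-aldol cleavage.

Step 22
Reactants: 30 keto alkene
Product: 31 CNP0185951.1 (target)
Conditions: DMDO, acetone/CH2Cl2, −20 °C
Reagents that add atoms: dimethyldioxirane, CC1(C)OO1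
Why: Dioxirane epoxidation takes the only electron-rich alkene, and A(1,3) strain between C15 and C6 fixes H6 in the alkene plane so that ring A shields one face and oxygen arrives on the outer face on the side of O6, which gives the trans (4R,5R)-epoxide.

Compound list
1 | (−)-quinic acid, (1S,3R,4S,5R)-1,3,4,5-tetrahydroxycyclohexanecarboxylic acid | O[C@@]1(C(=O)O)C[C@@H](O)[C@@H](O)[C@H](O)C1 | starting material
2 | methyl quinate, O4/O5 bridged by (2S,3S)-2,3-dimethoxybutane-2,3-diyl | O[C@@]1(C(=O)OC)C[C@@H](O)[C@H]2O[C@@](OC)(C)[C@](OC)(C)O[C@@H]2C1 | intermediate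
3 | triol, CO2Me of 2 reduced to CH2OH | O[C@@]1(CO)C[C@@H](O)[C@H]2O[C@@](OC)(C)[C@](OC)(C)O[C@@H]2C1 | intermediate
4 | 3-hydroxy-4,5-(butane-2,3-diacetal)cyclohexanone | O=C1C[C@@H](O)[C@H]2O[C@@](OC)(C)[C@](OC)(C)O[C@@H]2C1 | intermediate
5 | 3-mesylate of 4 | O=C1C[C@@H](OS(C)(=O)=O)[C@H]2O[C@@](OC)(C)[C@](OC)(C)O[C@@H]2C1 | intermediate
6 | (4R,5R)-4,5-dihydroxycyclohex-2-enone butane-2,3-diacetal | O=C1C=C[C@H]2O[C@@](OC)(C)[C@](OC)(C)O[C@@H]2C1 | intermediate
7 | TMS enol ether of the 3-methyl ketone, methyl axial | C[Si](C)(C)OC1=C[C@@H](C)[C@H]2O[C@@](OC)(C)[C@](OC)(C)O[C@@H]2C1 | intermediate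
8 | (4R,5R)-4,5-dihydroxy-3-methylcyclohex-2-enone butane-2,3-diacetal | O=C1C=C(C)[C@H]2O[C@@](OC)(C)[C@](OC)(C)O[C@@H]2C1 | intermediate
9 | (4R,5R)-4,5-dihydroxy-3-methylcyclohex-2-enone | O=C1C=C(C)[C@@H](O)[C@H](O)C1 | intermediate
10 | (4R,5R)-4,5-bis(tert-butyldimethylsilyloxy)-3-methylcyclohex-2-enone | CC1=CC(=O)C[C@@H](O[Si](C)(C)C(C)(C)C)[C@@H]1O[Si](C)(C)C(C)(C)C | intermediate
11 | cyclobutanone | O=C1CCC1 | starting material
12 | N-isopropylcyclobutanimine | CC(C)N=C1CCC1 | intermediate
13 | iodomethane | CI | starting material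
14 | lithium N-isopropyl-N-(cyclobut-1-enyl)amide | [Li]N(C(C)C)C1=CCC1 | intermediate
15 | N-isopropyl-2-methylcyclobutanimine (racemic) | CC1CCC1=NC(C)C | intermediate
16 | 2-methylcyclobutanone (racemic) | CC1CCC1=O | intermediate
17 | 1-methyl-2-(tert-butyldimethylsilyloxy)cyclobutene | CC1=C(O[Si](C)(C)C(C)(C)C)CC1 | intermediate
18 | cis-anti-cis six-four-four photoadduct, C6 ketone | C[C@]12[C@H](C(=O)C[C@@H](O[Si](C)(C)C(C)(C)C)[C@@H]1O[Si](C)(C)C(C)(C)C)[C@@]3(C)CC[C@@]23O[Si](C)(C)C(C)(C)C | intermediate
19 | 7-methylene ketone | C[C@]12[C@H](C(=O)C(=C)[C@@H](O[Si](C)(C)C(C)(C)C)[C@@H]1O[Si](C)(C)C(C)(C)C)[C@@]3(C)CC[C@@]23O[Si](C)(C)C(C)(C)C | intermediate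
20 | allylic alcohol, O6 cis to C4 and O8 | C[C@]12[C@H]([C@@H](O)C(=C)[C@@H](O[Si](C)(C)C(C)(C)C)[C@@H]1O[Si](C)(C)C(C)(C)C)[C@@]3(C)CC[C@@]23O[Si](C)(C)C(C)(C)C | intermediate
21 | 2-(bromomethyl)acrylic acid | C=C(CBr)C(=O)O | starting material
22 | 2-(acetoxymethyl)acrylic acid | C=C(COC(C)=O)C(=O)O | intermediate
23 | mixed anhydride of 22 and 2,4,6-trichlorobenzoic acid | C=C(COC(C)=O)C(=O)OC(=O)c1c(Cl)cc(Cl)cc1Cl | intermediate
24 | O6 2-(acetoxymethyl)acrylate of 20 | C[C@]12[C@H]([C@@H](OC(=O)C(=C)COC(C)=O)C(=C)[C@@H](O[Si](C)(C)C(C)(C)C)[C@@H]1O[Si](C)(C)C(C)(C)C)[C@@]3(C)CC[C@@]23O[Si](C)(C)C(C)(C)C | intermediate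
25 | tetracyclic 13-acetoxy-7(11)-en-12,6-olide, tris-TBS | C[C@]12[C@H]([C@H]4OC(=O)C(COC(C)=O)=C4[C@@H](O[Si](C)(C)C(C)(C)C)[C@@H]1O[Si](C)(C)C(C)(C)C)[C@@]3(C)CC[C@@]23O[Si](C)(C)C(C)(C)C | intermediate
26 | tetracyclic 8,9-diol, O1-TBS | C[C@]12[C@H]([C@H]4OC(=O)C(COC(C)=O)=C4[C@@H](O)[C@@H]1O)[C@@]3(C)CC[C@@]23O[Si](C)(C)C(C)(C)C | intermediate
27 | methacrylic anhydride | C=C(C)C(=O)OC(=O)C(C)=C | starting material
28 | tetracyclic 8-O-methacrylate, 9-OH, O1-TBS | C[C@]12[C@H]([C@H]4OC(=O)C(COC(C)=O)=C4[C@@H](OC(=O)C(C)=C)[C@@H]1O)[C@@]3(C)CC[C@@]23O[Si](C)(C)C(C)(C)C | intermediate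
29 | ten-membered (4E)-diene, C1 TBS enol ether | C=C(C)C(=O)O[C@@H]1C2=C(COC(C)=O)C(=O)O[C@@H]2/C=C(C)/CC/C(O[Si](C)(C)C(C)(C)C)=C(C)\[C@H]1O | intermediate
30 | (4E,10S)-1-oxo alkene | C=C(C)C(=O)O[C@@H]1C2=C(COC(C)=O)C(=O)O[C@@H]2/C=C(C)/CCC(=O)[C@@H](C)[C@H]1O | intermediate
31 | CNP0185951.1, (4R,5R,6S,8R,9R,10S) | C=C(C)C(=O)O[C@@H]1C2=C(COC(C)=O)C(=O)O[C@@H]2[C@H]2O[C@]2(C)CCC(=O)[C@@H](C)[C@H]1O | target

Total step count: 22.
Longest linear sequence: 18 (steps 1–8, 12–14, 16–22).

Steps most likely to fail

1. Step 12.
   - What may go wrong: the tetrasubstituted alkene may add too slowly, so that enone dimerisation and hydrogen abstraction take over. Head-to-tail or facial selectivity may also erode, because three contiguous quaternary carbons are made.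
   - Fallback: a temporary silicon tether. It sets out from 10 and 16 and returns at 18. Brief HF·pyridine treatment of 10 frees the less hindered C8 hydroxyl to give the C9-mono-TBS hydroxy enone F1. Ketone 16 is converted with iPr2Si(OTf)2/Et3N into the enol silyl triflate F2, which silylates F1 (2,6-lutidine) to the tethered enone F3. Irradiation then runs intramolecularly: the O8–Si–O1 bridge brings the cyclobutene to the face of O8, anti to O9, and forces C1 onto C10, giving the bridged photoadduct F4. HF·pyridine removes the silylene to give the C8,C1-diol F5, and TBSOTf/2,6-lutidine silylates both oxygens, which is 18.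

2. Step 20.
   - What may go wrong: the released 1,5-diene may drain away by Cope rearrangement, or the diyl may cleave C2–C3, both leading to the divinylcyclohexane skeleton. C4=C5 is no longer conjugated at this stage. Radical polymerisation of the methacrylate is a further risk.
   - Fallback: ketonisation as a sink. It sets out from 25 and returns at 30. Exhaustive desilylation of 25 (aq. HF, MeCN, 40 °C) gives the triol F6. Only its C8 hydroxyl is acylated by 27, since C9 is neopentylic and C1 tertiary, to give the methacrylate F7. Heating F7 in toluene containing pivalic acid opens the tricycle to the enol F8. F8 tautomerises to the C1 ketone before a Cope rearrangement can set in, so the 1,5-diene never accumulates and 30 is reached directly.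

3. Step 17.
   - What may go wrong: the metathesis may stall, because both alkenes are 1,1-disubstituted and C7 is flanked by two branched carbons.
   - Fallback: aldol, lactonisation, dehydration. It sets out from 18 and returns at 25. TMSOTf/Et3N converts 18 into the C6–C7 TMS enol ether F9. Ozonolysis (O3, then Me2S) of commercial methyl 2-(acetoxymethyl)acrylate gives methyl 3-acetoxy-2-oxopropanoate F10. A Mukaiyama aldol addition (TiCl4, CH2Cl2, −78 °C) joins them at C7, anti to O8, to give the aldol adduct F11 (C11 epimers). NaBH4/CeCl3·7H2O reduces C6 from the convex face and the alkoxide closes onto the ester to give the 11-hydroxy lactone F12. SOCl2/pyridine then eliminates away from the acetoxy-bearing C13, towards H7, which gives 25.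

Further compounds
F1 | step 12 | (4R,5R)-4-(tert-butyldimethylsilyloxy)-5-hydroxy-3-methylcyclohex-2-enone | CC1=CC(=O)C[C@@H](O)[C@@H]1O[Si](C)(C)C(C)(C)C
F2 | step 12 | diisopropyl(2-methylcyclobut-1-enyloxy)silyl triflate | CC1=C(O[Si](C(C)C)(C(C)C)OS(=O)(=O)C(F)(F)F)CC1
F3 | step 12 | enone tethered through O8–Si(iPr)2–O1 to the cyclobutene | CC1=CC(=O)C[C@@H](O[Si](C(C)C)(C(C)C)OC2=C(C)CC2)[C@@H]1O[Si](C)(C)C(C)(C)C
F4 | step 12 | silylene-bridged cis-anti-cis photoadduct | C[C@]12[C@H](C(=O)C[C@@H](O[Si]4(C(C)C)C(C)C)[C@@H]1O[Si](C)(C)C(C)(C)C)[C@@]3(C)CC[C@@]23O4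
F5 | step 12 | photoadduct with free C8 and C1 hydroxyls, O9-TBS | C[C@]12[C@H](C(=O)C[C@@H](O)[C@@H]1O[Si](C)(C)C(C)(C)C)[C@@]3(C)CC[C@@]23O
F6 | step 20 | tetracyclic butenolide 1,8,9-triol | C[C@]12[C@H]([C@H]4OC(=O)C(COC(C)=O)=C4[C@@H](O)[C@@H]1O)[C@@]3(C)CC[C@@]23O
F7 | step 20 | tetracyclic 8-O-methacrylate with free C1 and C9 hydroxyls | C[C@]12[C@H]([C@H]4OC(=O)C(COC(C)=O)=C4[C@@H](OC(=O)C(C)=C)[C@@H]1O)[C@@]3(C)CC[C@@]23O
F8 | step 20 | ten-membered (4E)-diene with free C1 enol | C=C(C)C(=O)O[C@@H]1C2=C(COC(C)=O)C(=O)O[C@@H]2/C=C(C)/CC/C(O)=C(C)\[C@H]1O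
F9 | step 17 | C6–C7 TMS enol ether of 18 | C[C@]12[C@H](C(O[Si](C)(C)C)=C[C@@H](O[Si](C)(C)C(C)(C)C)[C@@H]1O[Si](C)(C)C(C)(C)C)[C@@]3(C)CC[C@@]23O[Si](C)(C)C(C)(C)C
F10 | step 17 | methyl 3-acetoxy-2-oxopropanoate | COC(=O)C(=O)COC(C)=O
F11 | step 17 | C7 aldol adduct (C11 epimers) | C[C@]12[C@H](C(=O)[C@H](C(O)(COC(C)=O)C(=O)OC)[C@@H](O[Si](C)(C)C(C)(C)C)[C@@H]1O[Si](C)(C)C(C)(C)C)[C@@]3(C)CC[C@@]23O[Si](C)(C)C(C)(C)C
F12 | step 17 | 11-hydroxy-13-acetoxy-12,6-olide (C11 epimers) | C[C@]12[C@H]([C@H]4OC(=O)C(O)(COC(C)=O)[C@@H]4[C@@H](O[Si](C)(C)C(C)(C)C)[C@@H]1O[Si](C)(C)C(C)(C)C)[C@@]3(C)CC[C@@]23O[Si](C)(C)C(C)(C)C
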